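The plan rests on cutting the C3–C4 bond of the quinic acid ring. C3 and C4 carry cis oxygens and O4 is trans to O5; this 3,4-cis-4,5-trans triol pattern on the cyclohexane is what a samarium-mediated pinacol coupling delivers when two aldehydes close beside an existing alkoxy carbon. One operation therefore makes the carbocycle, the C3–C4 bond and both carbinol stereocentres. The precursor is an acyclic 1,6-dialdehyde, benzyl 2-(benzyloxymethoxy)-4-(silyloxy)-5-oxo-2-(2-oxoethyl)pentanoate, whose C1 and C5 stereocentres come from a catalytic asymmetric keto ester aldol and a hydroxyl-directed reduction. Galloylation of O4, O3 and O5 in turn and one global hydrogenolysis finish the synthesis.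

Key step: step 7

Remark: ring positions use quinic acid numbering (C1 bears the carboxyl group); open-chain intermediates are named as pentanoates or hexenoates.
Assumption: O1 is carried through the ring closure as a benzyloxymethyl (BOM) ether, not a bulky silyl ether, because O3 must end up syn to O1 and a small chelating group turns that 1,3-diaxial contact into a samarium chelate; the BOM group also leaves in the final hydrogenolysis.
Assumption: dibenzyl oxalate, 2-(trimethylsilyloxy)buta-1,3-diene and 3,4,5-tris(benzyloxy)benzoic acid are bought.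
Remark: the three galloyl esters are identical and are introduced one per step (O4, O3, then O5 after desilylation), so a minor regioisomeric monoester or an acyl shift between neighbouring ring oxygens converges on the same tris-ester.

Step 1
Reactants: 1 dibenzyl oxalate; 2 allylmagnesium bromide
Product: 4 benzyl 2-oxopent-4-enoate, via bromomagnesium hemiketal alkoxide 3 (not isolated)
Conditions: 2 (1.0 equiv, Et2O) added to 1, THF, −78 °C; sat. aq. NH4Cl at −78 °C
Reagents that add atoms: none
Why: Grignard mono-addition to an oxalate diester works because the chelated tetrahedral alkoxide 3 survives at −78 °C and collapses to the keto ester only on quench, so a second addition is avoided; no stereocentre is formed.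

Step 2
Reactants: 4 benzyl 2-oxopent-4-enoate; 5 2-(trimethylsilyloxy)buta-1,3-diene
Product: 7 benzyl (2S)-2-hydroxy-4-oxo-2-(prop-2-en-1-yl)hex-5-enoate, via trimethylsilyl ether 6 (not isolated)
Conditions: Cu(OTf)2 (10 mol %), 2,2-bis[(4S)-4-tert-butyl-4,5-dihydrooxazol-2-yl]propane (11 mol %), THF, −78 °C; then 1 M HCl, THF, 0 °C
Reagents that add atoms: none
Why: In this catalytic enantioselective Mukaiyama aldol addition the keto ester chelates divalent copper through both carbonyl oxygens, a tert-butyl group of the ligand blocks the re face of the ketone, and the enol silane terminus adds to the si face to set the C1 carbinol as (2S); silyl transfer gives 6, which dilute acid cleaves.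

Step 3
Reactants: 7 benzyl (2S)-2-hydroxy-4-oxo-2-(prop-2-en-1-yl)hex-5-enoate
Product: 8 benzyl (2S,4R)-2,4-dihydroxy-2-(prop-2-en-1-yl)hex-5-enoate
Conditions: Me4NBH(OAc)3 (5 equiv), MeCN/AcOH (1:1), −30 °C; aq. potassium sodium tartrate
Reagents that add atoms: none
Why: In this Evans–Saksena hydroxyl-directed reduction the tertiary hydroxyl exchanges onto boron and delivers hydride internally through a chair with the allyl arm equatorial and the flatter ester axial, which should place the new C5 oxygen anti to O1 along the allyl-bearing chain (4R, the 1,5-trans relationship of the ring) and reduce the enone 1,2.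

Step 4
Reactants: 8 benzyl (2S,4R)-2,4-dihydroxy-2-(prop-2-en-1-yl)hex-5-enoate
Product: 9 benzyl (2S,4R)-4-(tert-butyldimethylsilyloxy)-2-hydroxy-2-(prop-2-en-1-yl)hex-5-enoate
Conditions: TBSCl (1.2 equiv), imidazole (2.5 equiv), DMF, 0 °C → rt
Reagents that add atoms: tert-butyldimethylsilyl chloride (TBSCl), CC(C)(C)[Si](C)(C)Cl
Why: Silylation with a silyl chloride and imidazole should take only the secondary allylic hydroxyl, since the tertiary α-hydroxy ester is too hindered and electron-poor to react, and no stereocentre is touched.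

Step 5
Reactants: 9 benzyl (2S,4R)-4-(tert-butyldimethylsilyloxy)-2-hydroxy-2-(prop-2-en-1-yl)hex-5-enoate
Product: 10 benzyl (2S,4R)-2-[(benzyloxy)methoxy]-4-(tert-butyldimethylsilyloxy)-2-(prop-2-en-1-yl)hex-5-enoate
Conditions: BOMCl (4 equiv), iPr2NEt (6 equiv), Bu4NI (0.2 equiv), ClCH2CH2Cl, 50 °C
Reagents that add atoms: benzyl chloromethyl ether (BOMCl), ClCOCc1ccccc1
Why: Alkoxymethylation with an α-halo ether (activated in situ as the iodomethyl ether) is electrophilic enough to etherify a hindered tertiary alcohol under a mild amine base that threatens neither the silyl ether nor the ester.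

Step 6
Reactants: 10 benzyl (2S,4R)-2-[(benzyloxy)methoxy]-4-(tert-butyldimethylsilyloxy)-2-(prop-2-en-1-yl)hex-5-enoate
Product: 12 benzyl (2R,4R)-2-[(benzyloxy)methoxy]-4-(tert-butyldimethylsilyloxy)-5-oxo-2-(2-oxoethyl)pentanoate, via bis-ozonide 11 (not isolated)
Conditions: O3, CH2Cl2, −78 °C until faint blue; then PPh3, −78 °C → rt; used at once
Reagents that add atoms: ozone, [O-][O+]=O
Why: Ozonolysis with reductive work-up converts both terminal alkenes through their ozonides into aldehydes, the benzyl, acetal and silyl groups tolerate brief ozone exposure at −78 °C, and immediate use of the α-silyloxy aldehyde guards C5 against epimerisation (the C1 descriptor changes to R only through priority rules).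

Step 7
Reactants: 12 benzyl (2R,4R)-2-[(benzyloxy)methoxy]-4-(tert-butyldimethylsilyloxy)-5-oxo-2-(2-oxoethyl)pentanoate
Product: 13 benzyl 1-O-[(benzyloxy)methyl]-5-O-(tert-butyldimethylsilyl)quinate
Conditions: SmI2 (0.1 M in THF, 3 equiv), t-BuOH (3 equiv), no HMPA, slow addition of 12 (final 0.01 M), −78 °C → −20 °C; aq. NaHCO3/potassium sodium tartrate
Reagents that add atoms: none
Why: Each aldehyde accepts one electron from divalent samarium, and the two ketyl radical anions, held together by trivalent samarium bridging both oxygens, join carbon to carbon to form C3–C4. The closest known reaction is the SmI2 pinacol cyclisation of 1,6-dialdehydes, such as sugar-derived hexodialdoses, to cis-cyclohexane-1,2-diols. The single ring formed, the six-membered carbocycle, closes by intramolecular ketyl–ketyl coupling between the two chain termini, so all six ring carbons lie in the tether and no exo or endo choice arises. The cis relationship of O3 and O4 follows from the samarium bridge, O4 goes trans to O5 because the metal-bound ketyl oxygen avoids the neighbouring silyloxy group sterically and electrostatically, and O3 syn to O1 is supported by chelation of samarium to the benzyloxymethyl ether oxygens. The step needs diastereoselectivity for this one cis-diol and chemoselectivity for the aldehydes: O5 is a silyl ether, not an acyl group, so the C5–O bond is not reductively cleaved, the benzyl ester is inert without HMPA, and high dilution suppresses intermolecular coupling.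

Step 8
Reactants: 13 benzyl 1-O-[(benzyloxy)methyl]-5-O-(tert-butyldimethylsilyl)quinate; 14 3,4,5-tris(benzyloxy)benzoic acid
Product: 15 benzyl 1-O-[(benzyloxy)methyl]-5-O-(tert-butyldimethylsilyl)-4-O-[3,4,5-tris(benzyloxy)benzoyl]quinate
Conditions: 14 (1.05 equiv), DCC (1.1 equiv), DMAP (0.1 equiv), CH2Cl2, −20 °C → 0 °C
Reagents that add atoms: none
Why: Steglich esterification (carbodiimide activation, DMAP acyl transfer) with one equivalent of acid should stop after one ester, placed on the equatorial O4 because the axial O3 lies 1,3-diaxial to the C1 acetal oxygen and reacts more slowly; no stereocentre is touched.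

Step 9
Reactants: 15 benzyl 1-O-[(benzyloxy)methyl]-5-O-(tert-butyldimethylsilyl)-4-O-[3,4,5-tris(benzyloxy)benzoyl]quinate; 14 3,4,5-tris(benzyloxy)benzoic acid
Product: 16 benzyl 1-O-[(benzyloxy)methyl]-5-O-(tert-butyldimethylsilyl)-3,4-bis-O-[3,4,5-tris(benzyloxy)benzoyl]quinate
Conditions: 14 (2 equiv), DCC (2.2 equiv), DMAP (1 equiv), CH2Cl2, rt → 40 °C
Reagents that add atoms: none
Why: Steglich esterification with excess activated acid, a full equivalent of DMAP and mild warming should acylate the hindered axial O3, which is the only free hydroxyl left, so no selectivity is required and no stereocentre is touched.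

Step 10
Reactants: 16 benzyl 1-O-[(benzyloxy)methyl]-5-O-(tert-butyldimethylsilyl)-3,4-bis-O-[3,4,5-tris(benzyloxy)benzoyl]quinate
Product: 17 benzyl 1-O-[(benzyloxy)methyl]-3,4-bis-O-[3,4,5-tris(benzyloxy)benzoyl]quinate
Conditions: HF·pyridine, pyridine/THF, 0 °C → rt
Reagents that add atoms: none
Why: Fluoride-mediated desilylation with pyridine-buffered HF·pyridine should cleave the secondary silyl ether without touching the acetal, the esters or any stereocentre, and the weakly acidic medium disfavours both base-promoted acyl migration from O4 to O5 and lactonisation of O5 onto the benzyl ester.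

Step 11
Reactants: 17 benzyl 1-O-[(benzyloxy)methyl]-3,4-bis-O-[3,4,5-tris(benzyloxy)benzoyl]quinate; 14 3,4,5-tris(benzyloxy)benzoic acid
Product: 18 benzyl 1-O-[(benzyloxy)methyl]-3,4,5-tris-O-[3,4,5-tris(benzyloxy)benzoyl]quinate
Conditions: 14 (1.5 equiv), DCC (1.6 equiv), DMAP (0.5 equiv), CH2Cl2, 0 °C → rt
Reagents that add atoms: none
Why: Steglich esterification of the single free, equatorial O5 hydroxyl needs no selectivity, O1 being blocked as the acetal, and no stereocentre is touched.

Step 12
Reactants: 18 benzyl 1-O-[(benzyloxy)methyl]-3,4,5-tris-O-[3,4,5-tris(benzyloxy)benzoyl]quinate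
Product: 19 3,4,5-tri-O-galloylquinic acid (CNP0148451.1)
Conditions: H2 (1 atm), Pd(OH)2/C, THF/MeOH (1:1), rt; filtration under argon
Reagents that add atoms: none
Why: Catalytic hydrogenolysis should cleave the nine aryl benzyl ethers, the benzyl ester and the benzyl group of the BOM ether, whose hemiformal then loses formaldehyde, while the galloyl esters and all four stereocentres are untouched under neutral conditions.

Compound list
1 | dibenzyl oxalate | O=C(OCc1ccccc1)C(=O)OCc1ccccc1 | starting material
2 | allylmagnesium bromide | C=CC[Mg]Br | starting material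
3 | bromomagnesium alkoxide of benzyl 2-(benzyloxy)-2-hydroxypent-4-enoate (tetrahedral adduct, racemic) | C=CCC(O[Mg]Br)(OCc1ccccc1)C(=O)OCc1ccccc1 | intermediate
4 | benzyl 2-oxopent-4-enoate | C=CCC(=O)C(=O)OCc1ccccc1 | intermediate
5 | 2-(trimethylsilyloxy)buta-1,3-diene | C=CC(=C)O[Si](C)(C)C | starting material
6 | benzyl (2S)-4-oxo-2-(prop-2-en-1-yl)-2-(trimethylsilyloxy)hex-5-enoate | C=CC[C@@](O[Si](C)(C)C)(C(=O)OCc1ccccc1)CC(=O)C=C | intermediate
7 | benzyl (2S)-2-hydroxy-4-oxo-2-(prop-2-en-1-yl)hex-5-enoate | C=CC[C@@](O)(C(=O)OCc1ccccc1)CC(=O)C=C | intermediate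
8 | benzyl (2S,4R)-2,4-dihydroxy-2-(prop-2-en-1-yl)hex-5-enoate | C=CC[C@@](O)(C(=O)OCc1ccccc1)C[C@@H](O)C=C | intermediate
9 | benzyl (2S,4R)-4-(tert-butyldimethylsilyloxy)-2-hydroxy-2-(prop-2-en-1-yl)hex-5-enoate | C=CC[C@@](O)(C(=O)OCc1ccccc1)C[C@@H](O[Si](C)(C)C(C)(C)C)C=C | intermediate
10 | benzyl (2S,4R)-2-[(benzyloxy)methoxy]-4-(tert-butyldimethylsilyloxy)-2-(prop-2-en-1-yl)hex-5-enoate | C=CC[C@@](OCOCc1ccccc1)(C(=O)OCc1ccccc1)C[C@@H](O[Si](C)(C)C(C)(C)C)C=C | intermediate
11 | bis-ozonide of 10 (both alkenes as 1,2,4-trioxolanes, mixture of epimers at the ozonide carbons) | C1(OCOO1)C[C@@](OCOCc2ccccc2)(C(=O)OCc2ccccc2)C[C@@H](O[Si](C)(C)C(C)(C)C)C1OCOO1 | intermediate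
12 | benzyl (2R,4R)-2-[(benzyloxy)methoxy]-4-(tert-butyldimethylsilyloxy)-5-oxo-2-(2-oxoethyl)pentanoate | O=CC[C@@](OCOCc1ccccc1)(C(=O)OCc1ccccc1)C[C@@H](O[Si](C)(C)C(C)(C)C)C=O | intermediate
13 | benzyl 1-O-[(benzyloxy)methyl]-5-O-(tert-butyldimethylsilyl)quinate (O3/O4 cis, O4/O5 trans, O1 cis to O3) | CC(C)(C)[Si](C)(C)O[C@@H]1C[C@](OCOCc2ccccc2)(C(=O)OCc2ccccc2)C[C@@H](O)[C@H]1O | intermediate
14 | 3,4,5-tris(benzyloxy)benzoic acid | OC(=O)c1cc(OCc2ccccc2)c(OCc2ccccc2)c(OCc2ccccc2)c1 | starting material
15 | benzyl 1-O-[(benzyloxy)methyl]-5-O-(tert-butyldimethylsilyl)-4-O-[3,4,5-tris(benzyloxy)benzoyl]quinate | CC(C)(C)[Si](C)(C)O[C@@H]1C[C@](OCOCc2ccccc2)(C(=O)OCc2ccccc2)C[C@@H](O)[C@H]1OC(=O)c1cc(OCc2ccccc2)c(OCc2ccccc2)c(OCc2ccccc2)c1 | intermediate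
16 | benzyl 1-O-[(benzyloxy)methyl]-5-O-(tert-butyldimethylsilyl)-3,4-bis-O-[3,4,5-tris(benzyloxy)benzoyl]quinate | CC(C)(C)[Si](C)(C)O[C@@H]1C[C@](OCOCc2ccccc2)(C(=O)OCc2ccccc2)C[C@@H](OC(=O)c2cc(OCc3ccccc3)c(OCc3ccccc3)c(OCc3ccccc3)c2)[C@H]1OC(=O)c1cc(OCc2ccccc2)c(OCc2ccccc2)c(OCc2ccccc2)c1 | intermediate
17 | benzyl 1-O-[(benzyloxy)methyl]-3,4-bis-O-[3,4,5-tris(benzyloxy)benzoyl]quinate (O5 free) | O[C@@H]1C[C@](OCOCc2ccccc2)(C(=O)OCc2ccccc2)C[C@@H](OC(=O)c2cc(OCc3ccccc3)c(OCc3ccccc3)c(OCc3ccccc3)c2)[C@H]1OC(=O)c1cc(OCc2ccccc2)c(OCc2ccccc2)c(OCc2ccccc2)c1 | intermediate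
18 | benzyl 1-O-[(benzyloxy)methyl]-3,4,5-tris-O-[3,4,5-tris(benzyloxy)benzoyl]quinate | O=C(O[C@@H]1C[C@](OCOCc2ccccc2)(C(=O)OCc2ccccc2)C[C@@H](OC(=O)c2cc(OCc3ccccc3)c(OCc3ccccc3)c(OCc3ccccc3)c2)[C@H]1OC(=O)c1cc(OCc2ccccc2)c(OCc2ccccc2)c(OCc2ccccc2)c1)c1cc(OCc2ccccc2)c(OCc2ccccc2)c(OCc2ccccc2)c1 | intermediate
19 | 3,4,5-tri-O-galloylquinic acid (CNP0148451.1) | O=C(O[C@@H]1C[C@](O)(C(=O)O)C[C@@H](OC(=O)c2cc(O)c(O)c(O)c2)[C@H]1OC(=O)c1cc(O)c(O)c(O)c1)c1cc(O)c(O)c(O)c1 | target

Total step count: 12. Longest linear sequence: 12 steps (steps 1–12; the galloyl donor 14 is bought and enters in steps 8, 9 and 11).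

Steps most likely to fail

Step 7 (key step). The ketyl coupling may show poor facial selectivity, since the all-cis O3/O4/O5 diol has fewer 1,3-diaxial contacts in its chair. Over-reduction may expel the C5 silyloxy group, and the dialdehyde may epimerise at C5 or simply be reduced before it cyclises. The fallback sets out from diene 10 and gives up the pinacol closure. Ring-closing metathesis with second-generation Grubbs catalyst (CH2Cl2, 40 °C) should give benzyl (1S,5R)-1-[(benzyloxy)methoxy]-5-(tert-butyldimethylsilyloxy)cyclohex-3-ene-1-carboxylate F1. Dihydroxylation with OsO4 (cat.) and N-methylmorpholine N-oxide in acetone/H2O should then occur on the face opposite to the allylic silyloxy group and the ester, giving the cis-diol and rejoining the route at 13.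

Step 3. The internal hydride delivery may show weak or reversed facial selectivity, because the allyl and ester substituents on the directing carbinol differ only modestly in size. The fallback sets out from 7 and uses reagent control. Luche reduction (NaBH4, CeCl3·7H2O, MeOH, −78 °C) gives 8 together with its C4 epimer, benzyl (2S,4S)-2,4-dihydroxy-2-(prop-2-en-1-yl)hex-5-enoate F2. A Sharpless kinetic resolution of the mixture (Ti(OiPr)4, L-(+)-diisopropyl tartrate, t-BuOOH, 4 Å sieves, CH2Cl2, −20 °C) should epoxidise the (4S)-carbinol faster, to benzyl (2S,4S)-2,4-dihydroxy-4-[(2R)-oxiran-2-yl]-2-(prop-2-en-1-yl)butanoate F3. The (4R)-allylic alcohol is left behind, separated, and the route is rejoined at 8.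

Step 2. The silyloxydiene may react along other paths: cycloaddition-type closure, or oxa-Michael cyclisation of the adduct to a tetrahydropyranone. The β,γ-unsaturated keto ester may isomerise into conjugation, and the enantioselectivity may erode with this less usual nucleophile. The fallback sets out from 4 and uses a better-behaved nucleophile. The same Cu(OTf)2/bis(oxazoline) catalyst with 1-(ethylsulfanyl)-1-(trimethylsilyloxy)ethene should give benzyl (2S)-2-[2-(ethylsulfanyl)-2-oxoethyl]-2-(trimethylsilyloxy)pent-4-enoate F4. Acidic work-up then gives benzyl (2S)-2-[2-(ethylsulfanyl)-2-oxoethyl]-2-hydroxypent-4-enoate F5. Liebeskind–Srogl coupling of the thioester with tributyl(vinyl)stannane (Pd2(dba)3, tri(2-furyl)phosphine, copper thiophene-2-carboxylate CuTC with monovalent copper, THF, rt) installs the vinyl ketone and rejoins the route at 7.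

Further compounds
F1 | step 7 | benzyl (1S,5R)-1-[(benzyloxy)methoxy]-5-(tert-butyldimethylsilyloxy)cyclohex-3-ene-1-carboxylate | CC(C)(C)[Si](C)(C)O[C@@H]1C[C@](OCOCc2ccccc2)(C(=O)OCc2ccccc2)CC=C1
F2 | step 3 | benzyl (2S,4S)-2,4-dihydroxy-2-(prop-2-en-1-yl)hex-5-enoate | C=CC[C@@](O)(C(=O)OCc1ccccc1)C[C@H](O)C=C
F3 | step 3 | benzyl (2S,4S)-2,4-dihydroxy-4-[(2R)-oxiran-2-yl]-2-(prop-2-en-1-yl)butanoate | C=CC[C@@](O)(C(=O)OCc1ccccc1)C[C@H](O)[C@H]1CO1
F4 | step 2 | benzyl (2S)-2-[2-(ethylsulfanyl)-2-oxoethyl]-2-(trimethylsilyloxy)pent-4-enoate | C=CC[C@@](O[Si](C)(C)C)(C(=O)OCc1ccccc1)CC(=O)SCC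
F5 | step 2 | benzyl (2S)-2-[2-(ethylsulfanyl)-2-oxoethyl]-2-hydroxypent-4-enoate | C=CC[C@@](O)(C(=O)OCc1ccccc1)CC(=O)SCC
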